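**Retrosynthetic overview**

- The target is two 3-acyl-5-prenylphloroglucinol rings joined through a 6-methylheptane-1,1-diyl carbon. Its only stereocentres are the two α-carbons of the aryl ketones, each a CH bearing CH3, C2H5 and the aroyl C=O, so each can be made from a planar α-acyl radical by forming its Cα–CH3 bond.
- Key disconnection: both Cα–CH3 bonds at once, leading back to the stereorandom bis(2-bromobutanoyl) dimer hexaacetate 7 and two molecules of methylzinc iodide 10, joined by an enantioconvergent nickel/pybox Negishi coupling.
- Compound 7 comes from Friedel–Crafts acylation of phloroglucinol with 2-bromobutanoyl bromide, acid-catalysed bridging of two ketones with 6-methylheptanal, and acid-catalysed peracetylation.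
- After the coupling: ammonolysis of the acetates, O-allylation of the hydroxyls para to the acyl groups, Claisen shift to the single free ring carbon, and cross-metathesis with 2-methyl-2-butene.
- No ring is formed anywhere; both benzene rings are bought as phloroglucinol.

Key step: step 5

Remark on the chemistry: the sense of induction of a given pybox antipode on this new substrate class cannot be predicted with confidence; i-Pr-pybox is used as whichever enantiomer delivers the (R,R) product in first runs.

**Step 1**
Reactants: 1 phloroglucinol; 2 2-bromobutanoyl bromide (racemic)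
Product: 3 2-bromo-1-(2,4,6-trihydroxyphenyl)butan-1-one (racemic)
Conditions: AlCl3 (3.5 equiv), PhNO2/CH2Cl2, 0 °C → rt; ice/1 M HCl
Reagents that add atoms: none
Why: Friedel–Crafts acylation of the threefold-symmetric ring (all three CH equivalent) stops after one acyl group because the ketone deactivates the ring, and the acidic medium and work-up should leave the ortho hydroxyls unable to displace the secondary bromide, so the open α-bromo ketone is obtained as the racemate.

**Step 2**
Reactants: 3 2-bromo-1-(2,4,6-trihydroxyphenyl)butan-1-one (two molecules; 2.5–3 equiv used); 4 6-methylheptanal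
Product: 6 1,1-bis[3-(2-bromobutanoyl)-2,4,6-trihydroxyphenyl]-6-methylheptane (mixture of all stereoisomers at the two CHBr carbons), via ortho-quinone methide 5 (not isolated)
Conditions: TsOH·H2O (10 mol %), AcOH/THF, 25–40 °C; excess 3 recovered
Reagents that add atoms: none
Why: Acid-catalysed hydroxyalkylation of one of the two equivalent ring CH of 3 by the aldehyde and loss of water give ortho-quinone methide 5, which a second molecule of 3 traps through its ring CH in a Friedel–Crafts-type conjugate addition; the excess of 3 should hold back oligomers, the absence of base keeps the bromides in place, and the configuration at CHBr is irrelevant because it is erased in step 5.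

**Step 3**
Reactants: 6 1,1-bis[3-(2-bromobutanoyl)-2,4,6-trihydroxyphenyl]-6-methylheptane
Product: 7 1,1-bis[2,4,6-triacetoxy-3-(2-bromobutanoyl)phenyl]-6-methylheptane (mixture of all stereoisomers at the two CHBr carbons)
Conditions: Ac2O (12 equiv), Sc(OSO2CF3)3 (5 mol %), MeCN, 0 °C → rt
Reagents that add atoms: acetic anhydride, CC(=O)OC(C)=O
Why: Lewis-acid-catalysed acetylation (esterification with Ac2O) should cap all six phenols, the hydrogen-bonded and flanked ones included, without the amine base that would let an ortho phenoxide close onto CHBr to a benzofuranone.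

**Step 4**
Reactants: 8 iodomethane; 9 zinc (dust)
Product: 10 methylzinc iodide (solution in DMA)
Conditions: Zn dust (1.5 equiv, activated with I2, 5 mol %), DMA, 25–40 °C; solution decanted and titrated with I2
Reagents that add atoms: none
Why: Direct oxidative insertion of activated zinc into the C–I bond in a polar amide solvent is a standard preparation of alkylzinc iodides and gives a titratable solution of 10.

**Step 5**
Reactants: 7 1,1-bis[2,4,6-triacetoxy-3-(2-bromobutanoyl)phenyl]-6-methylheptane; 10 methylzinc iodide (two molecules; 3.5 equiv used)
Product: 11 1,1-bis{2,4,6-triacetoxy-3-[(2R)-2-methylbutanoyl]phenyl}-6-methylheptane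
Conditions: methylzinc iodide 10 (3.5 equiv, i.e. 1.75 per C–Br), NiCl2(MeOCH2CH2OMe) (20 mol %), the appropriate enantiomer of i-Pr-pybox [2,6-bis(4-isopropyl-4,5-dihydrooxazol-2-yl)pyridine] (26 mol %), glyme/THF/DMA, −30 °C; sat. aq NH4Cl at −30 °C
Reagents that add atoms: none
Why: Proposed new method: a monovalent nickel–pybox complex abstracts the bromine atom from either epimer of a CHBr carbon to give the same planar α-acyl radical, which is captured by the chiral divalent methylnickel complex formed by transmetalation from 10, and reductive elimination from the resulting trivalent alkyl(methyl)nickel species forms the Cα–CH3 bond; the closest known reaction type is the nickel/pybox-catalysed enantioconvergent Negishi coupling of racemic α-bromo ketones with arylzinc halides and of racemic α-bromo amides with alkylzinc halides, the new elements being an alkylzinc partner on an α-bromo ketone, the di-ortho-acetoxy aryl ketone and two reacting sites in one molecule. This cycle runs once at each of the two C–Br carbons, so two molecules of 10 are consumed per molecule of 7, each delivering one CH3 group, and no ring is closed. Each of the two new stereocentres is set under catalyst control by the pybox-bound nickel at the radical-capture and reductive-elimination stage, independently of the remote second site and of the configuration of the starting CHBr carbon, so all stereoisomers of 7 should converge on the (R,R) product and any mismatch at one site should end up mainly in the separable (R,S) diastereomers. The step needs chemoselectivity for C–Br over six aryl acetates and over the product ketone, which the low nucleophilicity and basicity of methylzinc iodide at −30 °C should secure, while the acetates in turn keep the ortho oxygens from displacing bromide to close benzofuranones. The competing process to watch is two-electron reduction to a zinc enolate, which would give the debrominated butanoyl ketone or accept an acetyl group from an ortho acetate.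

**Step 6**
Reactants: 11 1,1-bis{2,4,6-triacetoxy-3-[(2R)-2-methylbutanoyl]phenyl}-6-methylheptane
Product: 12 1,1-bis{2,4,6-trihydroxy-3-[(2R)-2-methylbutanoyl]phenyl}-6-methylheptane
Conditions: NH3 (7 M in MeOH, excess), THF, −20 → 0 °C; cold aq NaH2PO4
Reagents that add atoms: none
Why: Ammonolysis of aryl acetates (aminolysis of activated esters) is fast under cold, weakly basic conditions in which the hindered tertiary α-CH of the ketones is not deprotonated, and each phenoxide set free makes its ketone a vinylogous carboxylate of still lower α-acidity, so both stereocentres should be retained.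

**Step 7**
Reactants: 12 1,1-bis{2,4,6-trihydroxy-3-[(2R)-2-methylbutanoyl]phenyl}-6-methylheptane
Product: 13 1,1-bis{2,4-dihydroxy-3-[(2R)-2-methylbutanoyl]-6-(prop-2-enyloxy)phenyl}-6-methylheptane (allyl ether at the hydroxyl para to each acyl group)
Conditions: allyl bromide (2.1 equiv, slow addition), K2CO3 (2.2 equiv), acetone, 0 °C → rt
Reagents that add atoms: allyl bromide, C=CCBr
Why: Williamson etherification with a mild carbonate base should take place at the most acidic and least encumbered hydroxyl of each ring, the one para to the acyl group, since the two ortho hydroxyls are hydrogen-bonded to the ketone or flanked on both sides; any allyl group that lands instead on the ortho hydroxyl next to the free ring CH, or on that carbon itself, ends up at the same carbon after step 8.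

**Step 8**
Reactants: 13 1,1-bis{2,4-dihydroxy-3-[(2R)-2-methylbutanoyl]-6-(prop-2-enyloxy)phenyl}-6-methylheptane
Product: 14 1,1-bis{2,4,6-trihydroxy-3-[(2R)-2-methylbutanoyl]-5-(prop-2-enyl)phenyl}-6-methylheptane
Conditions: PhNEt2 (degassed), 180 °C (microwave, sealed), 20–40 min; cold 1 M HCl wash
Reagents that add atoms: none
Why: Aromatic Claisen rearrangement ([3,3]-sigmatropic shift followed by tautomerisation) can deliver each allyl group only to the one unsubstituted ortho carbon, because the other ortho carbon carries the bridge and the para carbon the acyl group; the weakly basic solvent scavenges acid that would cyclise the ortho-allylphenols, and the short heating time is chosen to spare the α-stereocentres.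

**Step 9**
Reactants: 14 1,1-bis{2,4,6-trihydroxy-3-[(2R)-2-methylbutanoyl]-5-(prop-2-enyl)phenyl}-6-methylheptane
Product: 15 1,1-bis{2,4,6-trihydroxy-3-[(2R)-2-methylbutanoyl]-5-(3-methylbut-2-enyl)phenyl}-6-methylheptane (CNP0245910.1)
Conditions: 2-methyl-2-butene (ca. 50 equiv), second-generation Grubbs catalyst (H2IMes)(PCy3)Cl2Ru=CHPh (10 mol %), CH2Cl2, 40 °C, sealed
Reagents that add atoms: 2-methyl-2-butene, CC=C(C)C
Why: Olefin cross-metathesis with a large excess of the trisubstituted olefin exchanges each terminal CH2 for an isopropylidene group with loss of propene, tolerates free phenols and ketones, and touches neither stereocentre.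

**Compound list**

1 | phloroglucinol | Oc1cc(O)cc(O)c1 | starting material
2 | 2-bromobutanoyl bromide (racemic) | CCC(Br)C(Br)=O | starting material
3 | 2-bromo-1-(2,4,6-trihydroxyphenyl)butan-1-one (racemic) | CCC(Br)C(=O)c1c(O)cc(O)cc1O | intermediate
4 | 6-methylheptanal | CC(C)CCCCC=O | starting material
5 | 4-(2-bromobutanoyl)-3,5-dihydroxy-6-(6-methylheptylidene)cyclohexa-2,4-dien-1-one (ortho-quinone methide, not isolated) | CCC(Br)C(=O)C1=C(O)C(=CCCCCC(C)C)C(=O)C=C1O | intermediate
6 | 1,1-bis[3-(2-bromobutanoyl)-2,4,6-trihydroxyphenyl]-6-methylheptane (all stereoisomers at CHBr) | CCC(Br)C(=O)c1c(O)cc(O)c(C(CCCCC(C)C)c2c(O)cc(O)c(C(=O)C(Br)CC)c2O)c1O | intermediate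
7 | 1,1-bis[2,4,6-triacetoxy-3-(2-bromobutanoyl)phenyl]-6-methylheptane (all stereoisomers at CHBr) | CCC(Br)C(=O)c1c(OC(C)=O)cc(OC(C)=O)c(C(CCCCC(C)C)c2c(OC(C)=O)cc(OC(C)=O)c(C(=O)C(Br)CC)c2OC(C)=O)c1OC(C)=O | intermediate
8 | iodomethane | CI | starting material
9 | zinc | [Zn] | starting material
10 | methylzinc iodide | C[Zn]I | intermediate
11 | 1,1-bis{2,4,6-triacetoxy-3-[(2R)-2-methylbutanoyl]phenyl}-6-methylheptane | CC[C@@H](C)C(=O)c1c(OC(C)=O)cc(OC(C)=O)c(C(CCCCC(C)C)c2c(OC(C)=O)cc(OC(C)=O)c(C(=O)[C@H](C)CC)c2OC(C)=O)c1OC(C)=O | intermediate
12 | 1,1-bis{2,4,6-trihydroxy-3-[(2R)-2-methylbutanoyl]phenyl}-6-methylheptane | CC[C@@H](C)C(=O)c1c(O)cc(O)c(C(CCCCC(C)C)c2c(O)cc(O)c(C(=O)[C@H](C)CC)c2O)c1O | intermediate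
13 | 1,1-bis{2,4-dihydroxy-3-[(2R)-2-methylbutanoyl]-6-(prop-2-enyloxy)phenyl}-6-methylheptane | CC[C@@H](C)C(=O)c1c(O)cc(OCC=C)c(C(CCCCC(C)C)c2c(OCC=C)cc(O)c(C(=O)[C@H](C)CC)c2O)c1O | intermediate
14 | 1,1-bis{2,4,6-trihydroxy-3-[(2R)-2-methylbutanoyl]-5-(prop-2-enyl)phenyl}-6-methylheptane | CC[C@@H](C)C(=O)c1c(O)c(CC=C)c(O)c(C(CCCCC(C)C)c2c(O)c(CC=C)c(O)c(C(=O)[C@H](C)CC)c2O)c1O | intermediate
15 | 1,1-bis{2,4,6-trihydroxy-3-[(2R)-2-methylbutanoyl]-5-(3-methylbut-2-enyl)phenyl}-6-methylheptane (CNP0245910.1) | CC[C@@H](C)C(=O)c1c(O)c(CC=C(C)C)c(O)c(C(CCCCC(C)C)c2c(O)c(CC=C(C)C)c(O)c(C(=O)[C@H](C)CC)c2O)c1O | target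

**Step count**

Total step count: 9. Longest linear sequence: 8 steps (steps 1, 2, 3, 5, 6, 7, 8 and 9 from phloroglucinol 1); step 4 prepares the zinc reagent in a one-step side branch.

**Steps most likely to fail**

Step 5 (proposed new method). The hindered α-acyl radical may not be captured by the methylnickel complex with useful facial selectivity. Bromide may also be lost by reduction to a zinc enolate, which then protonates or takes an acetyl group from an ortho acetate. The fallback uses only known chemistry, sets out from phloroglucinol 1 and aldehyde 4, and comes back to the route at 12. Commercial (R)-2-methylbutanoic acid F1 is converted with oxalyl chloride and catalytic DMF in CH2Cl2 into (R)-2-methylbutanoyl chloride F2. F2 acylates 1 (AlCl3, PhNO2/CH2Cl2, held at 0 °C to limit ketene-type racemisation) to give (2R)-2-methyl-1-(2,4,6-trihydroxyphenyl)butan-1-one F3, whose enantiopurity is checked and upgraded by crystallisation if needed. F3 (2.5 equiv) is then bridged with 4 under the conditions of step 2 (TsOH·H2O, AcOH/THF) to give 12 directly, and steps 7–9 follow unchanged.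

Step 7. Control over the number and site of the allyl groups may be lost. One ring may take two allyl groups while the other takes none, or alkylation may occur at the hydroxyl flanked by acyl group and bridge, from which no Claisen shift to the free ring carbon is possible. The fallback sets out from 12 and comes back at the target 15 (no new compound, F0). Direct C-prenylation of the phenoxide of 12 with prenyl bromide (2.2 equiv) in 10 % aqueous KOH at 0 °C should alkylate each ring at its only free ring carbon. The protic medium favours C- over O-alkylation, as is usual for acylphloroglucinols. This replaces steps 7–9 by one step and needs no heating.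

Step 8. The two α-stereocentres may partly epimerise by thermal enolisation of the chelated aryl ketones, and the diarylmethine bridge may scramble by retro-Friedel–Crafts cleavage at 180 °C. The fallback sets out from 12 and comes back at 15. O-Alkylation of the para hydroxyls with 3-chloro-3-methylbut-1-yne (K2CO3, KI, catalytic CuI, acetone, rt) gives 1,1-bis{2,4-dihydroxy-3-[(2R)-2-methylbutanoyl]-6-(2-methylbut-3-yn-2-yloxy)phenyl}-6-methylheptane F4. Semi-hydrogenation (H2, Pd/CaCO3 poisoned with Pb(OAc)2, quinoline, EtOAc) gives 1,1-bis{2,4-dihydroxy-3-[(2R)-2-methylbutanoyl]-6-(2-methylbut-3-en-2-yloxy)phenyl}-6-methylheptane F5. The Claisen rearrangement of these tertiary allyl ethers proceeds in toluene at about 100–110 °C and places a prenyl group directly on the free ortho carbon, giving 15 without the metathesis step.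

**Further compounds**

F1 | step 5 | (R)-2-methylbutanoic acid | CC[C@@H](C)C(=O)O
F2 | step 5 | (R)-2-methylbutanoyl chloride | CC[C@@H](C)C(Cl)=O
F3 | step 5 | (2R)-2-methyl-1-(2,4,6-trihydroxyphenyl)butan-1-one | CC[C@@H](C)C(=O)c1c(O)cc(O)cc1O
F0 | step 7 | none | none
F4 | step 8 | 1,1-bis{2,4-dihydroxy-3-[(2R)-2-methylbutanoyl]-6-(2-methylbut-3-yn-2-yloxy)phenyl}-6-methylheptane | CC[C@@H](C)C(=O)c1c(O)cc(OC(C)(C)C#C)c(C(CCCCC(C)C)c2c(OC(C)(C)C#C)cc(O)c(C(=O)[C@H](C)CC)c2O)c1O
F5 | step 8 | 1,1-bis{2,4-dihydroxy-3-[(2R)-2-methylbutanoyl]-6-(2-methylbut-3-en-2-yloxy)phenyl}-6-methylheptane | CC[C@@H](C)C(=O)c1c(O)cc(OC(C)(C)C=C)c(C(CCCCC(C)C)c2c(OC(C)(C)C=C)cc(O)c(C(=O)[C@H](C)CC)c2O)c1O
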